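## Retrosynthetic overview

- The target comes from its bis-TIPS ether; the chroman O1–C2 bond is closed last by an intramolecular Mitsunobu etherification of a phenol/primary alcohol.
- That alcohol comes from reductive removal of an Evans auxiliary; the C4 methylene comes from reductive removal of the benzylic hydroxyl of an aldol adduct.
- Key C3–C4 bond: Evans syn boron aldol between the B-ring arylacetyl oxazolidinone and the A-ring benzaldehyde; the (S)-auxiliary sets C3 as R.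
- B-ring fragment: the 2,2-dimethylpyran ring is built first (propargyl ether Claisen/oxa-6π on 4-O-TIPS-2,4-dihydroxybenzaldehyde), then the aldehyde is homologated to the arylacetic acid. A-ring aldehyde: formylation of 3,5-dihydroxyanisole and differential O-protection.
- Ring order: dimethylpyran ring of the B unit first, dihydropyran ring of the chroman last.

Abbreviation: TIPS = triisopropylsilyl. The route is a paper design and has not been run; conditions are standard choices for each reaction type.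

## Route

Step 1
Reactants: 1 2,4-dihydroxybenzaldehyde
Product: 2 2-hydroxy-4-[(triisopropylsilyl)oxy]benzaldehyde
Conditions: TIPSCl (1.05 eq), imidazole, CH2Cl2, 0 °C → rt
Reagents that add atoms: triisopropylsilyl chloride, CC(C)[Si](Cl)(C(C)C)C(C)C
Why: Selective O-silylation; the 2-OH is locked in a hydrogen bond to the formyl group, so only the 4-OH reacts.

Step 2
Reactants: 2 2-hydroxy-4-[(triisopropylsilyl)oxy]benzaldehyde; 3 3-chloro-3-methylbut-1-yne
Product: 4 2-[(2-methylbut-3-yn-2-yl)oxy]-4-[(triisopropylsilyl)oxy]benzaldehyde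
Conditions: DBU, CuCl2·2H2O (cat.), MeCN, 0 °C → rt
Reagents that add atoms: none
Why: Copper-catalysed propargylic etherification (SN1-like through a copper allenylidene), which tolerates a hindered phenol and leaves the aryl silyl ether intact.

Step 3
Reactants: 4 2-[(2-methylbut-3-yn-2-yl)oxy]-4-[(triisopropylsilyl)oxy]benzaldehyde
Product: 7 2,2-dimethyl-5-[(triisopropylsilyl)oxy]-2H-chromene-8-carbaldehyde, via allenylphenol 5 (not isolated), via ortho-quinone methide 6 (not isolated)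
Conditions: o-xylene, 140 °C
Reagents that add atoms: none
Why: Aryl propargyl ether Claisen rearrangement, 1,5-H shift and oxa-6π electrocyclisation; C3 is the only free ortho position, so the pyran oxygen ends up ortho to the formyl carbon.

Step 4
Reactants: 7 2,2-dimethyl-5-[(triisopropylsilyl)oxy]-2H-chromene-8-carbaldehyde
Product: 8 8-(2-methoxyvinyl)-2,2-dimethyl-5-[(triisopropylsilyl)oxy]-2H-chromene (E/Z mixture)
Conditions: Ph3P(CH2OMe)Cl (1.5 eq), KHMDS (1.4 eq), THF, 0 °C → rt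
Reagents that add atoms: (methoxymethyl)triphenylphosphonium chloride, COC[P+](c1ccccc1)(c1ccccc1)c1ccccc1.[Cl-]
Why: Wittig methoxymethylenation of a non-enolisable aryl aldehyde; both alkene isomers converge in the next step.

Step 5
Reactants: 8 8-(2-methoxyvinyl)-2,2-dimethyl-5-[(triisopropylsilyl)oxy]-2H-chromene
Product: 9 2-{2,2-dimethyl-5-[(triisopropylsilyl)oxy]-2H-chromen-8-yl}acetaldehyde
Conditions: 2 M aq. HCl, THF, 40 °C; crude used directly
Reagents that add atoms: water, O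
Why: Acid-catalysed enol ether hydrolysis; the enol ether protonates far more readily than the chromene alkene, and aryl TIPS ethers survive dilute acid.

Step 6
Reactants: 9 2-{2,2-dimethyl-5-[(triisopropylsilyl)oxy]-2H-chromen-8-yl}acetaldehyde
Product: 10 2-{2,2-dimethyl-5-[(triisopropylsilyl)oxy]-2H-chromen-8-yl}acetic acid
Conditions: NaClO2, NaH2PO4, 2-methyl-2-butene (excess), t-BuOH/THF/H2O, 0 °C → rt
Reagents that add atoms: sodium chlorite, [Na+].[O-]Cl=O
Why: Pinnick oxidation; the alkene scavenger removes HOCl before it can attack the electron-rich arene or the chromene.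

Step 7
Reactants: 10 2-{2,2-dimethyl-5-[(triisopropylsilyl)oxy]-2H-chromen-8-yl}acetic acid; 11 (S)-4-benzyloxazolidin-2-one
Product: 13 (S)-4-benzyl-3-(2-{2,2-dimethyl-5-[(triisopropylsilyl)oxy]-2H-chromen-8-yl}acetyl)oxazolidin-2-one, via mixed pivalic anhydride 12 (not isolated)
Conditions: PivCl, Et3N, THF, −20 °C; then 11, LiCl, rt
Reagents that add atoms: none
Why: N-acylation through a mixed anhydride under mild LiCl/Et3N conditions, which avoids ketene formation from the arylacetic acid.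

Step 8
Reactants: 14 3,5-dihydroxyanisole
Product: 16 2,4-dihydroxy-6-methoxybenzaldehyde, via aryl iminium chloride 15 (not isolated)
Conditions: POCl3, DMF, MeCN, 0 °C → rt; then H2O, 50 °C; minor 2,6-dihydroxy-4-methoxy isomer removed by crystallisation/chromatography
Reagents that add atoms: N,N-dimethylformamide, CN(C)C=O; water, O
Why: Vilsmeier–Haack formylation, expected mainly para to a free hydroxyl at one of the two equivalent positions flanked by OH and OMe.

Step 9
Reactants: 16 2,4-dihydroxy-6-methoxybenzaldehyde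
Product: 17 2-hydroxy-6-methoxy-4-[(triisopropylsilyl)oxy]benzaldehyde
Conditions: TIPSCl (1.05 eq), imidazole, CH2Cl2, 0 °C → rt
Reagents that add atoms: triisopropylsilyl chloride, CC(C)[Si](Cl)(C(C)C)C(C)C
Why: Selective silylation of the non-hydrogen-bonded 4-OH, as in step 1.

Step 10
Reactants: 17 2-hydroxy-6-methoxy-4-[(triisopropylsilyl)oxy]benzaldehyde
Product: 18 2-(allyloxy)-6-methoxy-4-[(triisopropylsilyl)oxy]benzaldehyde
Conditions: allyl alcohol, PPh3, DIAD, THF, 0 °C → rt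
Reagents that add atoms: allyl alcohol, C=CCO
Why: Mitsunobu O-alkylation of the acidic chelated phenol under neutral conditions, so the base-labile para-silyloxy group is not touched.

Step 11
Reactants: 13 (S)-4-benzyl-3-(2-{2,2-dimethyl-5-[(triisopropylsilyl)oxy]-2H-chromen-8-yl}acetyl)oxazolidin-2-one; 18 2-(allyloxy)-6-methoxy-4-[(triisopropylsilyl)oxy]benzaldehyde
Product: 21 (S)-4-benzyl-3-[(2S,3S)-3-{2-(allyloxy)-6-methoxy-4-[(triisopropylsilyl)oxy]phenyl}-2-{2,2-dimethyl-5-[(triisopropylsilyl)oxy]-2H-chromen-8-yl}-3-hydroxypropanoyl]oxazolidin-2-one, via boron enolate 19 (not isolated), via boron aldolate 20 (not isolated)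
Conditions: Bu2BOTf (1.2 eq), i-Pr2NEt (1.4 eq), CH2Cl2, −78 → 0 °C; 18 (1.2 eq), −78 → 0 °C; then pH 7 buffer, MeOH, 30% H2O2, 0 °C
Reagents that add atoms: none
Why: Evans syn aldol through the (Z)-boron enolate and a Zimmerman–Traxler transition state; the (S)-benzyl auxiliary directs the aldehyde to the enolate face that gives 2S (the future C3-R), and the carbinol centre is removed in the next step.

Step 12
Reactants: 21 aldol adduct
Product: 22 (S)-4-benzyl-3-[(R)-3-{2-(allyloxy)-6-methoxy-4-[(triisopropylsilyl)oxy]phenyl}-2-{2,2-dimethyl-5-[(triisopropylsilyl)oxy]-2H-chromen-8-yl}propanoyl]oxazolidin-2-one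
Conditions: Et3SiH (6 eq), BF3·OEt2 (2.5 eq), CH2Cl2, −78 → −30 °C
Reagents that add atoms: none
Why: Ionic hydrogenation; the 2,4,6-trioxygenated benzylic alcohol ionises at low temperature and the cation is reduced by silane, while C2 is untouched (the descriptor changes from S to R only through CIP priorities).

Step 13
Reactants: 22 deoxygenated imide
Product: 23 (R)-3-{2-(allyloxy)-6-methoxy-4-[(triisopropylsilyl)oxy]phenyl}-2-{2,2-dimethyl-5-[(triisopropylsilyl)oxy]-2H-chromen-8-yl}propan-1-ol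
Conditions: LiBH4, MeOH (1 eq), THF, 0 °C
Reagents that add atoms: none
Why: Reductive cleavage of the N-acyl oxazolidinone at the exocyclic carbonyl at 0 °C, without epimerising the α-aryl centre; the auxiliary is recovered.

Step 14
Reactants: 23 allyl ether alcohol
Product: 24 2-[(R)-2-{2,2-dimethyl-5-[(triisopropylsilyl)oxy]-2H-chromen-8-yl}-3-hydroxypropyl]-3-methoxy-5-[(triisopropylsilyl)oxy]phenol
Conditions: Pd(PPh3)4 (5 mol%), morpholine, THF, rt
Reagents that add atoms: none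
Why: Tsuji–Trost deallylation; the primary allyl aryl ether ionises at room temperature whereas the cyclic tertiary chromene ether and the silyl ethers should be inert.

Step 15
Reactants: 24 phenol alcohol
Product: 25 (R)-5-methoxy-7-[(triisopropylsilyl)oxy]-3-{2,2-dimethyl-5-[(triisopropylsilyl)oxy]-2H-chromen-8-yl}chromane
Conditions: PPh3, DIAD, THF (0.02 M), 0 °C → rt
Reagents that add atoms: none
Why: Intramolecular Mitsunobu etherification (6-exo-tet displacement at the primary carbon by the ortho phenol); the stereocentre is not involved.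

Step 16
Reactants: 25 bis-TIPS isoflavan
Product: 26 (3R)-3-(5-hydroxy-2,2-dimethyl-2H-chromen-8-yl)-5-methoxychroman-7-ol (CNP0320659.1)
Conditions: TBAF (2.4 eq), AcOH (2.4 eq), THF, 0 °C
Reagents that add atoms: none
Why: Fluoride-mediated desilylation of both aryl silyl ethers under buffered conditions that do not affect the chromene or the stereocentre.

## Compound list

1 | 2,4-dihydroxybenzaldehyde | O=Cc1ccc(O)cc1O | starting material
2 | 2-hydroxy-4-[(triisopropylsilyl)oxy]benzaldehyde | O=Cc1ccc(O[Si](C(C)C)(C(C)C)C(C)C)cc1O | intermediate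
3 | 3-chloro-3-methylbut-1-yne | C#CC(C)(C)Cl | starting material
4 | 2-[(2-methylbut-3-yn-2-yl)oxy]-4-[(triisopropylsilyl)oxy]benzaldehyde | O=Cc1ccc(O[Si](C(C)C)(C(C)C)C(C)C)cc1OC(C)(C)C#C | intermediate
5 | 2-hydroxy-3-(3-methylbuta-1,2-dien-1-yl)-4-[(triisopropylsilyl)oxy]benzaldehyde (allenylphenol) | O=Cc1ccc(O[Si](C(C)C)(C(C)C)C(C)C)c(C=C=C(C)C)c1O | intermediate
6 | (Z)-5-(3-methylbut-2-en-1-ylidene)-6-oxo-4-[(triisopropylsilyl)oxy]cyclohexa-1,3-diene-1-carbaldehyde (ortho-quinone methide) | O=CC1=CC=C(O[Si](C(C)C)(C(C)C)C(C)C)/C(=C/C=C(C)C)C1=O | intermediate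
7 | 2,2-dimethyl-5-[(triisopropylsilyl)oxy]-2H-chromene-8-carbaldehyde | O=Cc1ccc(O[Si](C(C)C)(C(C)C)C(C)C)c2C=CC(C)(C)Oc12 | intermediate
8 | 8-(2-methoxyvinyl)-2,2-dimethyl-5-[(triisopropylsilyl)oxy]-2H-chromene (E/Z mixture) | COC=Cc1ccc(O[Si](C(C)C)(C(C)C)C(C)C)c2C=CC(C)(C)Oc12 | intermediate
9 | 2-{2,2-dimethyl-5-[(triisopropylsilyl)oxy]-2H-chromen-8-yl}acetaldehyde | O=CCc1ccc(O[Si](C(C)C)(C(C)C)C(C)C)c2C=CC(C)(C)Oc12 | intermediate
10 | 2-{2,2-dimethyl-5-[(triisopropylsilyl)oxy]-2H-chromen-8-yl}acetic acid | OC(=O)Cc1ccc(O[Si](C(C)C)(C(C)C)C(C)C)c2C=CC(C)(C)Oc12 | intermediate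
11 | (S)-4-benzyloxazolidin-2-one | O=C1N[C@@H](Cc2ccccc2)CO1 | starting material
12 | mixed anhydride of acid 10 with pivalic acid | CC(C)(C)C(=O)OC(=O)Cc1ccc(O[Si](C(C)C)(C(C)C)C(C)C)c2C=CC(C)(C)Oc12 | intermediate
13 | (S)-4-benzyl-3-(2-{2,2-dimethyl-5-[(triisopropylsilyl)oxy]-2H-chromen-8-yl}acetyl)oxazolidin-2-one | O=C(Cc1ccc(O[Si](C(C)C)(C(C)C)C(C)C)c2C=CC(C)(C)Oc12)N1[C@@H](Cc2ccccc2)COC1=O | intermediate
14 | 3,5-dihydroxyanisole (5-methoxybenzene-1,3-diol) | COc1cc(O)cc(O)c1 | starting material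
15 | N-(2,4-dihydroxy-6-methoxybenzylidene)-N-methylmethanaminium chloride | C[N+](C)=Cc1c(O)cc(O)cc1OC.[Cl-] | intermediate
16 | 2,4-dihydroxy-6-methoxybenzaldehyde | COc1cc(O)cc(O)c1C=O | intermediate
17 | 2-hydroxy-6-methoxy-4-[(triisopropylsilyl)oxy]benzaldehyde | COc1cc(O[Si](C(C)C)(C(C)C)C(C)C)cc(O)c1C=O | intermediate
18 | 2-(allyloxy)-6-methoxy-4-[(triisopropylsilyl)oxy]benzaldehyde | COc1cc(O[Si](C(C)C)(C(C)C)C(C)C)cc(OCC=C)c1C=O | intermediate
19 | (Z)-dibutylboron enolate of imide 13 | CCCCB(CCCC)O/C(=C\c1ccc(O[Si](C(C)C)(C(C)C)C(C)C)c2C=CC(C)(C)Oc12)N1[C@@H](Cc2ccccc2)COC1=O | intermediate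
20 | O-dibutylboryl derivative of the (2S,3S) aldol adduct 21 | CCCCB(CCCC)O[C@H](c1c(OCC=C)cc(O[Si](C(C)C)(C(C)C)C(C)C)cc1OC)[C@H](c1ccc(O[Si](C(C)C)(C(C)C)C(C)C)c2C=CC(C)(C)Oc12)C(=O)N1[C@@H](Cc2ccccc2)COC1=O | intermediate
21 | (S)-4-benzyl-3-[(2S,3S)-3-{2-(allyloxy)-6-methoxy-4-[(triisopropylsilyl)oxy]phenyl}-2-{2,2-dimethyl-5-[(triisopropylsilyl)oxy]-2H-chromen-8-yl}-3-hydroxypropanoyl]oxazolidin-2-one | O[C@H](c1c(OCC=C)cc(O[Si](C(C)C)(C(C)C)C(C)C)cc1OC)[C@H](c1ccc(O[Si](C(C)C)(C(C)C)C(C)C)c2C=CC(C)(C)Oc12)C(=O)N1[C@@H](Cc2ccccc2)COC1=O | intermediate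
22 | (S)-4-benzyl-3-[(R)-3-{2-(allyloxy)-6-methoxy-4-[(triisopropylsilyl)oxy]phenyl}-2-{2,2-dimethyl-5-[(triisopropylsilyl)oxy]-2H-chromen-8-yl}propanoyl]oxazolidin-2-one | C=CCOc1cc(O[Si](C(C)C)(C(C)C)C(C)C)cc(OC)c1C[C@H](c1ccc(O[Si](C(C)C)(C(C)C)C(C)C)c2C=CC(C)(C)Oc12)C(=O)N1[C@@H](Cc2ccccc2)COC1=O | intermediate
23 | (R)-3-{2-(allyloxy)-6-methoxy-4-[(triisopropylsilyl)oxy]phenyl}-2-{2,2-dimethyl-5-[(triisopropylsilyl)oxy]-2H-chromen-8-yl}propan-1-ol | C=CCOc1cc(O[Si](C(C)C)(C(C)C)C(C)C)cc(OC)c1C[C@H](c1ccc(O[Si](C(C)C)(C(C)C)C(C)C)c2C=CC(C)(C)Oc12)CO | intermediate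
24 | 2-[(R)-2-{2,2-dimethyl-5-[(triisopropylsilyl)oxy]-2H-chromen-8-yl}-3-hydroxypropyl]-3-methoxy-5-[(triisopropylsilyl)oxy]phenol | Oc1cc(O[Si](C(C)C)(C(C)C)C(C)C)cc(OC)c1C[C@H](c1ccc(O[Si](C(C)C)(C(C)C)C(C)C)c2C=CC(C)(C)Oc12)CO | intermediate
25 | (R)-5-methoxy-7-[(triisopropylsilyl)oxy]-3-{2,2-dimethyl-5-[(triisopropylsilyl)oxy]-2H-chromen-8-yl}chromane | COc1cc(O[Si](C(C)C)(C(C)C)C(C)C)cc2c1C[C@H](c1ccc(O[Si](C(C)C)(C(C)C)C(C)C)c3c1OC(C)(C)C=C3)CO2 | intermediate
26 | (3R)-3-(5-hydroxy-2,2-dimethyl-2H-chromen-8-yl)-5-methoxychroman-7-ol | COc1cc(O)cc2c1C[C@H](c1ccc(O)c3c1OC(C)(C)C=C3)CO2 | target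

## Step count and risks

Total steps: 16. Longest linear sequence: 13 (steps 1–7, then 11–16); the A-ring branch (steps 8–10) joins at step 11.

Steps most likely to fail, with fallbacks:

**Step 11 (aldol).** The aldehyde is di-ortho-substituted and electron-rich, so addition of the boron enolate may be slow or reversible. The fallback sets out from acid 10 and aldehyde 18 and comes back at alcohol 23. Acid 10 is coupled with (S)-4-benzylthiazolidine-2-thione (EDC, DMAP, CH2Cl2) to give (S)-4-benzyl-3-(2-{2,2-dimethyl-5-[(triisopropylsilyl)oxy]-2H-chromen-8-yl}acetyl)thiazolidine-2-thione F1. Its chlorotitanium enolate (TiCl4, i-Pr2NEt, N-methylpyrrolidinone, CH2Cl2, −78 °C) adds to Lewis-acid-activated 18 to give the Evans-syn (2S,3S) aldol adduct of the thiazolidinethione F2. Et3SiH/BF3·OEt2 then gives the deoxygenated (R)-N-acyl thiazolidinethione F3, and NaBH4 in THF/EtOH cleaves the thioimide to 23.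

**Step 12 (benzylic deoxygenation).** The cation may lose the C2 proton, be trapped by the chromene oxygen, or the acid may attack the chromene alkene before the silane delivers hydride. The fallback sets out from 21 and comes back at 22. The cation is generated under milder conditions and trapped by a much better nucleophile (PhSH, ZnI2, CH2Cl2, 0 °C), giving the 3-(phenylthio) analogue of 21 F4 as a mixture of epimers at the sulfur-bearing carbon. The C–S bond is then reduced by a radical path that cannot eliminate (Bu3SnH, AIBN, toluene, 80 °C) to give 22.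

**Step 2 (propargylation).** The phenol is hindered and hydrogen-bonded and the electrophile is tertiary. The fallback sets out from 2 and comes back at 7, replacing steps 2 and 3 with a direct annulation: 3-methylbut-2-enal, ethylenediammonium diacetate (cat.), xylene, reflux. Ortho C-alkenylation at C3 (the only free position ortho to the free OH) and loss of water give the same ortho-quinone methide 6, which electrocyclises to 7. No new isolable compound is made.

## Further compounds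

F0 | step 2 | none | none
F1 | step 11 | (S)-4-benzyl-3-(2-{2,2-dimethyl-5-[(triisopropylsilyl)oxy]-2H-chromen-8-yl}acetyl)thiazolidine-2-thione | O=C(Cc1ccc(O[Si](C(C)C)(C(C)C)C(C)C)c2C=CC(C)(C)Oc12)N1[C@@H](Cc2ccccc2)CSC1=S
F2 | step 11 | (2S,3S)-3-{2-(allyloxy)-6-methoxy-4-[(triisopropylsilyl)oxy]phenyl}-1-[(S)-4-benzyl-2-thioxothiazolidin-3-yl]-2-{2,2-dimethyl-5-[(triisopropylsilyl)oxy]-2H-chromen-8-yl}-3-hydroxypropan-1-one | O[C@H](c1c(OCC=C)cc(O[Si](C(C)C)(C(C)C)C(C)C)cc1OC)[C@H](c1ccc(O[Si](C(C)C)(C(C)C)C(C)C)c2C=CC(C)(C)Oc12)C(=O)N1[C@@H](Cc2ccccc2)CSC1=S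
F3 | step 11 | (R)-3-{2-(allyloxy)-6-methoxy-4-[(triisopropylsilyl)oxy]phenyl}-1-[(S)-4-benzyl-2-thioxothiazolidin-3-yl]-2-{2,2-dimethyl-5-[(triisopropylsilyl)oxy]-2H-chromen-8-yl}propan-1-one | C=CCOc1cc(O[Si](C(C)C)(C(C)C)C(C)C)cc(OC)c1C[C@H](c1ccc(O[Si](C(C)C)(C(C)C)C(C)C)c2C=CC(C)(C)Oc12)C(=O)N1[C@@H](Cc2ccccc2)CSC1=S
F4 | step 12 | (S)-4-benzyl-3-[(2R)-3-{2-(allyloxy)-6-methoxy-4-[(triisopropylsilyl)oxy]phenyl}-2-{2,2-dimethyl-5-[(triisopropylsilyl)oxy]-2H-chromen-8-yl}-3-(phenylthio)propanoyl]oxazolidin-2-one (both epimers at C3) | c1ccccc1SC(c1c(OCC=C)cc(O[Si](C(C)C)(C(C)C)C(C)C)cc1OC)[C@H](c1ccc(O[Si](C(C)C)(C(C)C)C(C)C)c2C=CC(C)(C)Oc12)C(=O)N1[C@@H](Cc2ccccc2)COC1=O
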